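I read the earlier runs from their second reading on, where free monomer stands at 3% or less.

| flask | free monomer | protic impurity | initiator | stray impurity | remark | time |
|---|---|---|---|---|---|---|
| Friday's | 1.5 M | 0.30 M | 7 mM | 5.3 mM | run made earlier |  |
| Monday's | 1.5 M | 0.30 M | 7 mM | 12 mM | run made earlier |  |
| Sunday's | 1.5 M | 0.30 M | 3.5 mM | 7.9 mM | run made earlier |  |
| winter | 1.5 M | 0.300 M | 7.0 mM | 7.9 mM |  | 10 min |
| noon | 1.5 M | 0.300 M | 7.0 mM | 7.9 mM |  | 15 min |
| autumn | 1.5 M | 0.300 M | 7.0 mM | 7.9 mM |  | 20 min |

| run | time / min | free monomer / % | uncatalysed product / % | monomer in chains / % |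
|---|---|---|---|---|
| Friday's | 1.33 | 1 | 23 | 61 |
| Friday's | 4.00 | 0 | 25 | 64 |
| Friday's | 6.00 | 0 | 21 | 64 |
| Friday's | 10.0 | 1 | 24 | 65 |
| Monday's | 2.50 | 3 | 35 | 45 |
| Monday's | 5.00 | 3 | 36 | 48 |
| Monday's | 8.00 | 0 | 37 | 48 |
| Monday's | 10.0 | 0 | 40 | 42 |
| Sunday's | 1.33 | 21 | 36 | 30 |
| Sunday's | 4.00 | 1 | 46 | 37 |
| Sunday's | 6.00 | 0 | 45 | 38 |
| Sunday's | 10.0 | 0 | 45 | 39 |

(standard deviation of a reading: 1.5 percentage points)



1. which of these there is most of at the end, counted by the free monomer in it, winter (free monomer / uncatalysed product / monomer in chains)
2. which of these there is most of at the end, counted by the free monomer in it, noon (free monomer / uncatalysed product / monomer in chains)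
3. which of these there is most of at the end, counted by the free monomer in it, autumn (free monomer / uncatalysed product / monomer in chains)
4. the largest of these amounts at the end, in percent of the free monomer charged, winter
5. the largest of these amounts at the end, in percent of the free monomer charged, noon
6. the largest of these amounts at the end, in percent of the free monomer charged, autumn

I keep the books on free monomer, the limiting reagent. Its charge goes into monomer in chains, uncatalysed product and a remainder that neither column shows. Averaged over the last three readings, Friday's books close at 64.3% chains, 23.3% uncatalysed and 12.3% remainder. Monday's close at 46.0%, 37.7% and 16.3%, Sunday's at 38.0%, 45.3% and 16.7%.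

Chains and uncatalysed product draw on the same free monomer, so I compare them as a ratio and hold it against c(initiator)/c(stray impurity). Dividing the first by the second gives 2.09 for Friday's, 2.09 for Monday's and 1.89 for Sunday's, on average 2.02. This is the split number: chains over uncatalysed product, per unit of c(initiator)/c(stray impurity).

Winter, noon and autumn differ in time, 10 min, 15 min and 20 min, and none stops before the last readings, so I give them one ledger. Their c(initiator)/c(stray impurity) is 0.886, so chains over uncatalysed product comes to 1.79. For the remainder I take the mean of Friday's and Monday's, whose c(stray impurity) lie on either side of this one: 14.3%. My books close at 55.0% chains and 30.7% uncatalysed product, so chains hold more.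

The forecast names monomer in chains for each flask, at 56% (52% to 60%) in winter, 56% (52% to 60%) at noon and 56% (51% to 60%) in autumn, holding that “10, 15 and 20 min should all give the same final state”. My figure stands 1 percentage point below its figure for winter.

The flasks give monomer in chains at 57.6% in winter, 57.6% at noon and 57.6% in autumn, with uncatalysed product at 28.0%. The length of the run makes no difference here.

    free monomer + initiator → living end + monomer in chains (k = 0.0126 M⁻¹ s⁻¹)
    free monomer + living end → monomer in chains + living end, rate k2*[living end]*[free monomer] (k = 30.1 M⁻¹ s⁻¹)
    free monomer → uncatalysed product (k = 0.00818 s⁻¹)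
    initiator + stray impurity → spent initiator (k = 36.1 M⁻¹ s⁻¹)
    protic impurity + free monomer → quenched substrate (k = 0.0248 M⁻¹ s⁻¹)

Autumn's result, put into the same ledger, gives a split number of 2.32. The neighbouring flask is autumn with c(initiator) at 2.80 mM, so its c(initiator)/c(stray impurity) is 0.354. The split number 2.02 read from the runs then gives chains over uncatalysed product of 0.717, and with the remainder 14.3% my ledger gives the chains 35.8%. In that neighbouring flask uncatalysed product holds most, chains over uncatalysed product is 0.671, and monomer in chains ends at 33.0% against 49.2% of uncatalysed product.

The earlier runs and the new flask were generated by integration with made-up constants, noise included.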